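| setting | Monday's | Friday's | flask |
|---|---|---|---|
| substrate | 0.50 M | 0.75 M | 1.0 M |
| gas phase | 70 mM (held) | 70 mM (held) | 70 mM (held) |
| remark | run made earlier | run made earlier |  |
| time |  |  | 20 h |

| run | time / h | target / % | substrate / % |
|---|---|---|---|
| Monday's | 1.33 | 39.3 | 58.7 |
| Monday's | 2.50 | 69.4 | 26.7 |
| Monday's | 5.00 | 86.8 | 1.7 |
| Monday's | 8.00 | 74.9 | 0.6 |
| Monday's | 15.0 | 46.0 | 0 |
| Friday's | 1.33 | 36.2 | 61.6 |
| Friday's | 2.50 | 65.4 | 32.5 |
| Friday's | 5.00 | 86.1 | 3.9 |
| Friday's | 8.00 | 76.2 | 0.2 |
| Friday's | 15.0 | 47.8 | 0.1 |

(scatter of a reading: 0.5 percentage points)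

- the numbers in the tables scatter with a standard deviation of 0.5 percentage points
- at the start none of the gas phase is in solution

1. time up to 20 h at which target stands highest
2. the amount of target, in percent of the substrate charged, at that time

The trap I saw in these runs was to take a single pace for the substrate from the first reading, for the pace climbed: in Monday's run the substrate fell at 0.401 /h up to 1.33 h, but at 1.10 /h between 2.50 h and 5.00 h, faster, with no gas phase in solution at the start. By 5.00 h Monday's target read 86.8 % and Friday's 86.1 %, while Monday's target and substrate together already lacked 12 percentage points of the charge, which told me that a loss was about to matter. At the end, with Monday's substrate, the limiting reagent, down to 0.6 % at 8.00 h, the falling target could be timed, so I counted its halvings: the late half-life of target, the hours in which target halves once the substrate has nearly gone, came to 9.95 h in Monday's run and 10.4 h in Friday's. I therefore expected the flask to peak shortly after 5.00 h, close to Friday's reading, and then to halve its target at that pace.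

The forecast put the peak at 5.7 h with 85.5 %, calling this “an empirical extrapolation, not a fitted mechanism”.

The flask peaked at 5.30 h with 86.3 %, earlier than the forecast by 0.400 h and higher by 0.80 points.

    2 substrate → homo dimer (k = 1.32 × 10⁻⁶ /M/s)
    gas phase ⇌ dissolved gas, rate k2*(csat - [dissolved gas]) (kL = 0.00249 /s)
    dissolved gas ⇌ dormant form (K = 35.7, k = 0.0130 /s)
    substrate + dissolved gas → target (k = 0.00789 /M/s)
    dissolved gas + target → over-reaction product (k = 3.16 × 10⁻⁴ /M/s)

At 4.43 h in the flask, the substrate's half-life by its step to target stood at 0.74 h, and the target's by its step to over-reaction product at 19 h, 25.0 times longer. That early figure was also longer than my late half-life, which reckons the flask from 69.7 % at 10.0 h to 34.7 % at 20.0 h, where it held 34.8 %. Reckoned from Monday's 46.0 % at 15.0 h, the neighbour flask with 0.60 M of substrate comes to 32.5 % at 20.0 h, and it held 32.5 %.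

(The data were computed with made-up constants; scatter was added.)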